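## The problem

Compound 27 (labdane numbering is used for the target and all precursors) is a normal-series labdane. It is a trans-fused decalin (ring A: C1–C5, C10; ring B: C5–C10) with a C8=C17 exocyclic methylene, a 7α (axial) allylic hydroxyl, and at C9 a five-carbon chain ending in the (13R) tertiary vinyl carbinol.

The quaternary C10 bears an oxidised carbon, C20 (CH2OAc). No cheap labdane or decalin building block offers this, and an oxygen on C20 weakens both the C5=C10 alkene and the C10 cation on which a biomimetic cationic closure relies.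

Ring A carries a cis 2α,3α-diol that is differentiated: angelate on the equatorial O2, free axial O3 beside the gem-dimethyl C4. The axial 3α-oxygen is the opposite of what an epoxide-initiated cyclisation delivers.

C5, C9 and C10 are contiguous and can be set together by one chair–chair closure. C2/C3 can steer that closure, and C7 can be set afterwards by the rigid decalin. C13 lies five bonds from the nearest ring stereocentre, cannot be controlled by the ring, and has to be brought in.

The angelate isomerises easily to the tiglate, the tertiary allylic alcohol ionises in acid, and the finished molecule has three C=C bonds besides the enoate. A late dihydroxylation for the 2,3-diol is therefore ruled out.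

The feature that opens the key step is the arrangement around C4, C5 and C10. With C20 at the ester level, C5=C10 is a Michael acceptor whose α-carbon is C10. C4 is fully substituted and sits next to the oxygenated C3. A tertiary radical at C4 can therefore close ring A onto C5, and the resulting C10 α-ester radical can close ring B onto C9. The C8=C17 methylene is then the footprint of a sulfonyl group leaving from C17, and the cis-2,3-diol rides through as a chiral-pool acetonide.

## Retrosynthesis

**27 ⇒ 26.** The C7–O bond is cut last. The 7α-hydroxyl is allylic to C8=C17 and can be delivered by the decalin itself. A 7-oxygen carried from earlier would add a stereocentre to the open chain, need protection and compete with O2 in the acylation. 26 is simpler by one stereocentre and one hydroxyl. The forward reaction must pick the C7 methylene over C9–H and the angelate methyls, and deliver oxygen axially (α).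

**26 ⇒ 23 + 24, and 23 ⇒ 22 ⇒ 21 ⇒ 20.** The angelate at O2, the acetate at C20 and the protecting groups are removed, which returns everything to ester 20. Esterifying O2 after the diol is freed is preferred over carrying an angelate through the route, because an angelate would not survive hydride reduction of C20 and is prone to Z/E isomerisation. The price is a regioselective acylation, which the equatorial O2 should win against the axial, neopentyl O3. 20 is simpler by two acyl groups and has every alcohol masked.

**20 ⇒ 19 (key).** Both ring bonds C4–C5 and C9–C10 are cut in one operation. The C8=C17 alkene is traced back to a C8=C9 alkene carrying PhSO2 on C17, and C4 receives the oxalate oxygen from which its radical is made. This cut is preferred over C5–C10 or C8–C9 because it leaves an unbranched chain whose only stereocentres are C2, C3 and C13, all from the chiral pool, and because the ester at C20 makes the polarity of both closures right. 19 has no carbocycle and three fewer stereocentres than 20. The forward step must close two six-membered rings 6-endo, choose one face relative to the acetonide, give the trans ring fusion, and terminate before the C8 radical reaches the vinyl group.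

**19 ⇒ 18 ⇒ 7 + 17.** The C5=C10 double bond is cut by a Z-selective phosphonate olefination; the methyl oxalate of 18 is saponified to the cesium salt only afterwards. This cut divides the chain into two halves of similar size and puts the ester where the phosphonate needs it. It is better than a cut at C6–C7, which would need an sp3–sp3 coupling between two alkenes. The forward reaction must give the less stable geometry (ester cis to C6), on which the trans ring fusion depends.

**7 ⇒ 4 + 5, and 4 ⇒ 2 ⇒ 1.** The C1–C10 bond is cut by alkylation of phosphonoacetate 5. The two C4–CH3 bonds are cut by Grignard addition to the lactone carbonyl of 1, which supplies C1–C4 with the cis-diol already protected and in the right absolute configuration. The tertiary hydroxyl is capped as the methyl oxalate in 4. This group cannot cyclise onto the activated C1 (a free or silylated oxygen would close a tetrahydrofuran), and it is the latent radical precursor. The forward steps must differentiate primary from tertiary oxygen and achieve a clean SN2 reaction at a β-oxygenated primary carbon.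

**17 ⇒ 16 ⇒ 15 ⇒ 11 + 14; 11 ⇒ 9 ⇒ 8; 14 ⇒ 12 + 13.** The C6–C7 bond and the C8=C9 geometry are traced to a Johnson–Claisen rearrangement of allylic alcohol 15. Its C8–C9 bond is cut to aldehyde 11 and alkenyl bromide 14. A [3,3] shift is chosen over olefination of a ketone because C8 carries two CH2 groups of similar size that no Wittig-type reaction would tell apart. 11 is (R)-linalool (8) minus its isopropylidene end, so C13 comes from the chiral pool.

## Roads not taken

Alternative 1: (the obvious one) the same two ring bonds, C4–C5 and C9–C10, cut in a biomimetic epoxy-polyene cyclisation. The forward key step would treat the (S)-epoxide A1 of a 20-acetoxy geranyllinalool with a Lewis acid (cationic mode) or with Cp2TiCl (radical mode) to give the 3β-alcohol A2.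
- In the cationic mode the oxygen on C20 withdraws electron density from the C5=C10 alkene and from the C10 cation, and the C13 hydroxyl or the vinyl group can capture the C8 cation.
- In the radical mode the C8 radical has the linalyl vinyl group within reach for a 7-endo closure.
- In either mode A2 has the wrong configuration at C3 and no oxygen at C2. Ring A would still need oxidation, conversion into the 2-ene and dihydroxylation with OsO4 in the presence of two other alkenes.
- The chosen plan brings C2 and C3 in finished form and needs none of this.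

Alternative 2: ring system first, chain last; cuts at C9–C11 and C13–C14. A bicyclic 8-ketone A3 (rings A and B with the acetonide and the C20 acetate) would be extended at C9 by conjugate addition to methyl vinyl ketone to give diketone A4. The ring ketone would be methylenated to A5, and the vinyl group added to the C13 methyl ketone of A5 with a vinyl Grignard reagent.
- C13 is five bonds from C9, so this last addition has no facial bias and gives both epimers.
- The quaternary C10 with its oxidised carbon and the 2,3-diol would have to be built ring by ring in a long linear sequence.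
- C9 would be set by an equilibrating addition instead of a ring closure.
- The chosen plan is convergent and takes C13 from linalool.

Alternative 3: an enzymatic key step. A class 2 diterpene cyclase (copalyl diphosphate synthase type) or an engineered squalene–hopene cyclase would fold triene A6 into bicycle A7 with full control of C5, C9 and C10. Cytochrome P450 monooxygenases would then hydroxylate C2, C3 and C7.
- These cyclases hold the C20 methyl in a tight hydrophobic pocket, so acceptance of an oxidised C20 is doubtful.
- Three separate site- and face-selective hydroxylations would each need their own enzyme.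
- The chosen plan needs no oxidation of the ring system other than the allylic hydroxylation at C7, for which a small reagent suffices.

Key step: step 12

Assumption: commercial (R)-(−)-linalool is taken as enantiomerically pure; any (S)-enantiomer would be carried through as the C13 epimer.

## Route

Step 1
Reactants: 1 (3aR,6aR)-2,2-dimethyldihydrofuro[3,4-d][1,3]dioxol-4(3aH)-one (2,3-O-isopropylidene-D-erythronolactone)
Product: 2 2-[(4R,5R)-5-(hydroxymethyl)-2,2-dimethyl-1,3-dioxolan-4-yl]propan-2-ol
Conditions: MeMgBr (3 equiv), THF, 0 °C to rt; aq. NH4Cl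
Reagents that add atoms: methylmagnesium bromide, C[Mg]Br
Why: Double Grignard addition to the lactone carbonyl opens the ring and gives the tertiary carbinol (future C4 with both methyls) and the primary alcohol (future C1). The two acetonide stereocentres (future C3 and C2) are not touched, since addition is faster than enolisation of the α-alkoxy lactone.

Step 2
Reactants: 2 2-[(4R,5R)-5-(hydroxymethyl)-2,2-dimethyl-1,3-dioxolan-4-yl]propan-2-ol
Product: 4 2-[(4R,5R)-5-(hydroxymethyl)-2,2-dimethyl-1,3-dioxolan-4-yl]propan-2-yl methyl oxalate, via bis(methyl oxalate) 3 (not isolated)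
Conditions: ClC(O)CO2Me (2.5 equiv), Et3N, DMAP (cat.), CH2Cl2, 0 °C to rt; aqueous wash; then K2CO3 (0.1 equiv), MeOH, −10 °C
Reagents that add atoms: methyl chlorooxoacetate, COC(=O)C(=O)Cl
Why: Both hydroxyls are acylated, then base-catalysed transesterification in methanol releases only the unhindered primary alcohol; at the tert-alkyl oxalate methoxide attacks the distal methyl ester carbonyl, which is a degenerate exchange. The tertiary methyl oxalate serves as a non-participating protecting group for the next step and as the latent radical precursor for step 12.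

Step 3
Reactants: 4 2-[(4R,5R)-5-(hydroxymethyl)-2,2-dimethyl-1,3-dioxolan-4-yl]propan-2-yl methyl oxalate; 5 methyl 2-[bis(2,2,2-trifluoroethoxy)phosphoryl]acetate
Product: 7 methyl 2-[bis(2,2,2-trifluoroethoxy)phosphoryl]-3-[(4R,5R)-5-{2-[(methoxyoxalyl)oxy]propan-2-yl}-2,2-dimethyl-1,3-dioxolan-4-yl]propanoate (both C2 epimers), via primary triflate 6 (not isolated)
Conditions: Tf2O, 2,6-lutidine, CH2Cl2, −78 °C; then added to 5, NaH, 15-crown-5, THF, −20 °C to rt
Reagents that add atoms: none
Why: Malonate-type C-alkylation of the sodium enolate of the phosphonoacetate by SN2 displacement of a primary triflate; the triflate is chosen because C1 is β-oxygenated and flanked by a cis substituent. The new phosphonate-bearing centre becomes sp2 in step 10, so its configuration is irrelevant.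

Step 4
Reactants: 8 (R)-(−)-linalool [(3R)-3,7-dimethylocta-1,6-dien-3-ol]
Product: 9 triethyl{[(3R)-3,7-dimethylocta-1,6-dien-3-yl]oxy}silane
Conditions: Et3SiOTf, 2,6-lutidine, CH2Cl2, −78 to 0 °C
Reagents that add atoms: triethylsilyl trifluoromethanesulfonate, CC[Si](CC)(CC)OS(=O)(=O)C(F)(F)F
Why: Silylation of the hindered tertiary alcohol with the silyl triflate; it prevents lactol formation after the next step and leaves the C13 configuration untouched.

Step 5
Reactants: 9 triethyl{[(3R)-3,7-dimethylocta-1,6-dien-3-yl]oxy}silane
Product: 11 (4R)-4-methyl-4-(triethylsilyloxy)hex-5-enal, via ozonide 10 (not isolated)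
Conditions: O3 (1.0 equiv, Sudan Red 7B end point), CH2Cl2, −78 °C; then PPh3, −78 °C to rt
Reagents that add atoms: ozone, [O-][O+]=O
Why: Ozonolysis with reductive work-up; the electron-rich trisubstituted alkene is attacked much faster than the monosubstituted vinyl group next to the silyloxy-bearing quaternary carbon, and the indicator dye marks the end point.

Step 6
Reactants: 12 2,3-dibromopropene; 13 sodium benzenesulfinate
Product: 14 [(2-bromoprop-2-en-1-yl)sulfonyl]benzene
Conditions: DMF, rt
Reagents that add atoms: none
Why: S-Alkylation of the sulfinate by SN2 displacement of the allylic bromide; the vinylic bromide does not react.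

Step 7
Reactants: 11 (4R)-4-methyl-4-(triethylsilyloxy)hex-5-enal; 14 [(2-bromoprop-2-en-1-yl)sulfonyl]benzene
Product: 15 (6R)-6-methyl-2-methylidene-1-(phenylsulfonyl)-6-(triethylsilyloxy)oct-7-en-3-ol (both C3 epimers)
Conditions: CrCl2 (4 equiv), NiCl2 (2 mol %), DMF, rt
Reagents that add atoms: none
Why: Nozaki–Hiyama–Kishi coupling: zerovalent nickel inserts into the alkenyl bromide, the alkenyl group passes to chromium and adds to the aldehyde; sulfone and silyl ether are tolerated. The carbinol configuration is irrelevant because the centre becomes sp2 in step 8.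

Step 8
Reactants: 15 (6R)-6-methyl-2-methylidene-1-(phenylsulfonyl)-6-(triethylsilyloxy)oct-7-en-3-ol
Product: 16 ethyl (4Z,8R)-8-methyl-4-[(phenylsulfonyl)methyl]-8-(triethylsilyloxy)deca-4,9-dienoate
Conditions: MeC(OEt)3 (6 equiv), EtCO2H (cat.), 135 °C, EtOH distilled off
Reagents that add atoms: triethyl orthoacetate, CCOC(C)(OCC)OCC
Why: Johnson–Claisen rearrangement through a chair transition state with the C11 chain equatorial. It adds C5 and C6 and gives the trisubstituted alkene with C7 trans to C11 (CH2SO2Ph cis to C11), the geometry that makes C11 equatorial in ring B.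

Step 9
Reactants: 16 ethyl (4Z,8R)-8-methyl-4-[(phenylsulfonyl)methyl]-8-(triethylsilyloxy)deca-4,9-dienoate
Product: 17 (4Z,8R)-8-methyl-4-[(phenylsulfonyl)methyl]-8-(triethylsilyloxy)deca-4,9-dienal
Conditions: i-Bu2AlH (1.1 equiv), toluene, −78 °C; aq. potassium sodium tartrate
Reagents that add atoms: none
Why: Partial reduction of the ester to the aldehyde through the tetrahedral aluminate that is stable at −78 °C; sulfone, alkenes and silyl ether are inert.

Step 10
Reactants: 7 methyl 2-[bis(2,2,2-trifluoroethoxy)phosphoryl]-3-[(4R,5R)-5-{2-[(methoxyoxalyl)oxy]propan-2-yl}-2,2-dimethyl-1,3-dioxolan-4-yl]propanoate; 17 (4Z,8R)-8-methyl-4-[(phenylsulfonyl)methyl]-8-(triethylsilyloxy)deca-4,9-dienal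
Product: 18 methyl (2Z,6Z,10R)-2-({(4R,5R)-5-{2-[(methoxyoxalyl)oxy]propan-2-yl}-2,2-dimethyl-1,3-dioxolan-4-yl}methyl)-10-methyl-6-[(phenylsulfonyl)methyl]-10-(triethylsilyloxy)dodeca-2,6,11-trienoate
Conditions: 7, KN(SiMe3)2 (1.0 equiv), 18-crown-6, THF, −78 °C; then 17, −78 °C
Reagents that add atoms: none
Why: Still–Gennari variant of the Horner–Wadsworth–Emmons reaction: the bis(trifluoroethyl) phosphonate with a dissociated potassium counter-ion eliminates under kinetic control to the Z-enoate (ester cis to C6). This geometry is what later places C6 equatorial on ring A.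

Step 11
Reactants: 18 methyl (2Z,6Z,10R)-2-({(4R,5R)-5-{2-[(methoxyoxalyl)oxy]propan-2-yl}-2,2-dimethyl-1,3-dioxolan-4-yl}methyl)-10-methyl-6-[(phenylsulfonyl)methyl]-10-(triethylsilyloxy)dodeca-2,6,11-trienoate
Product: 19 cesium salt of the oxalate half-ester of 18 (the oxalate CO2Me replaced by CO2Cs)
Conditions: CsOH (1.0 equiv, 1 M aq.), THF, 0 °C to rt; concentrate
Reagents that add atoms: cesium hydroxide, [Cs+].[OH-]
Why: The oxalate methyl ester is far more electrophilic than the hindered conjugated methyl ester, so one equivalent of hydroxide saponifies it alone and gives the stable cesium oxalate.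

Step 12
Reactants: 19 cesium salt of the oxalate half-ester of 18
Product: 20 methyl (13R)-2α,3α-(isopropylidenedioxy)-13-(triethylsilyloxy)labda-8(17),14-dien-20-oate (trans-decalin; 5α-H; 9α-H; 10β-CO2Me)
Conditions: Ir[dF(CF3)ppy]2(dtbbpy)PF6 (2 mol %), DME–DMF 3:1 (0.01 M), H2O (10 equiv), 450 nm LEDs, 40 °C, argon
Reagents that add atoms: none
Why: Proposed new method: the excited trivalent-iridium complex oxidises the oxalate, two CO2 are lost and the tertiary C4 radical adds 6-endo-trig to C5, the β-carbon of the Z-enoate (ring A); the electrophilic tertiary α-ester radical at C10 then adds 6-endo-trig to C9 of the allyl sulfone (ring B), and the C8 radical expels PhSO2•, which the divalent-iridium state reduces to sulfinate, so the cycle is redox-neutral. The closest known reaction types are the photoredox conjugate addition of tert-alkyl oxalate radicals to β-substituted acrylates, the radical addition–fragmentation of allyl sulfones and radical polyene bicyclisations that pass through α-ester radicals; only their union in one cascade is new. Polarity alternates along the chain (nucleophilic C4 radical onto the acceptor carbon C5, electrophilic C10 radical onto the unactivated C8=C9 alkene), which favours both 6-endo modes over 5-exo attack at the fully substituted C10 and C8. C5 (H α) is set in a chair transition state of ring A in which the Z geometry places C6 equatorial, and the face is chosen by the acetonide: the chair with O2 equatorial and O3 axial avoids the syn-diaxial contact between O2 and a C4 methyl that the alternative chair must bear. C10 (CO2Me β, axial) and C9 (H α, chain β, equatorial) are set together in a chair–chair closure of ring B from the equatorial C6 tether, the C7/C11 trans geometry of the allyl sulfone putting C11 equatorial. β-Scission of the sulfonyl radical is much faster than 7-endo attack of the C8 radical on the C14=C15 vinyl group and fixes the new alkene as C8=C17. High dilution and the low stationary concentration of the reduced photocatalyst are relied on to let ring B close before the C10 radical is reduced.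

Step 13
Reactants: 20 methyl (13R)-2α,3α-(isopropylidenedioxy)-13-(triethylsilyloxy)labda-8(17),14-dien-20-oate
Product: 21 (13R)-2α,3α-(isopropylidenedioxy)-13-(triethylsilyloxy)labda-8(17),14-dien-20-ol
Conditions: LiAlH4, THF, 0 °C to reflux
Reagents that add atoms: none
Why: Hydride reduction of the hindered angular ester to the neopentyl primary alcohol; acetonide, silyl ether and the unactivated alkenes are inert to LiAlH4.

Step 14
Reactants: 21 (13R)-2α,3α-(isopropylidenedioxy)-13-(triethylsilyloxy)labda-8(17),14-dien-20-ol
Product: 22 (13R)-20-acetoxy-2α,3α-(isopropylidenedioxy)-13-(triethylsilyloxy)labda-8(17),14-diene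
Conditions: Ac2O, pyridine, DMAP (cat.), CH2Cl2, rt
Reagents that add atoms: acetic anhydride, CC(=O)OC(C)=O
Why: DMAP-catalysed acetylation of the only free hydroxyl in the molecule.

Step 15
Reactants: 22 (13R)-20-acetoxy-2α,3α-(isopropylidenedioxy)-13-(triethylsilyloxy)labda-8(17),14-diene
Product: 23 (13R)-20-acetoxylabda-8(17),14-diene-2α,3α,13-triol
Conditions: PPTS (0.3 equiv), MeOH, 45 °C
Reagents that add atoms: none
Why: Acid-catalysed transacetalisation and silyl ether methanolysis remove the acetonide and the tertiary triethylsilyl group in one operation. The weak pyridinium acid is chosen so that the tertiary allylic alcohol does not ionise, the exocyclic alkene does not migrate and the acetate stays.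

Step 16
Reactants: 23 (13R)-20-acetoxylabda-8(17),14-diene-2α,3α,13-triol; 24 angelic acid [(2Z)-2-methylbut-2-enoic acid]
Product: 26 (13R)-20-acetoxy-2α-angeloyloxylabda-8(17),14-diene-3α,13-diol, via angelic 2,4,6-trichlorobenzoic anhydride 25 (not isolated)
Conditions: 24 (1.5 equiv), 2,4,6-Cl3C6H2COCl, Et3N, toluene, rt; then 23, toluene, 75 °C
Reagents that add atoms: none
Why: Yamaguchi-type mixed-anhydride esterification; the equatorial 2α-hydroxyl is acylated in preference to the axial neopentyl 3α-hydroxyl and the tertiary 13-hydroxyl. Running without DMAP keeps the Z (angelate) geometry.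

Step 17
Reactants: 26 (13R)-20-acetoxy-2α-angeloyloxylabda-8(17),14-diene-3α,13-diol
Product: 27 (13R)-20-acetoxy-2α-angeloyloxylabda-8(17),14-diene-3α,7α,13-triol (target, CNP0251485.1)
Conditions: SeO2 (0.3 equiv), t-BuOOH (2 equiv), CH2Cl2, 0 °C to rt
Reagents that add atoms: selenium dioxide, O=[Se]=O; tert-butyl hydroperoxide, CC(C)(C)OO
Why: Allylic oxidation by ene reaction at C17 with removal of the axial 7α-hydrogen, then [2,3]-sigmatropic shift of the allylseleninic acid, which returns the double bond to C8=C17 and delivers oxygen axially to give the 7α-alcohol. The CH2 of the 1,1-disubstituted alkene reacts before the C9 methine, the electron-poor angelate alkene is slower, and the vinyl group has no allylic hydrogen.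

## Compound list

1 | (3aR,6aR)-2,2-dimethyldihydrofuro[3,4-d][1,3]dioxol-4(3aH)-one (2,3-O-isopropylidene-D-erythronolactone) | O=C1[C@@H]2OC(C)(C)O[C@@H]2CO1 | starting material
2 | 2-[(4R,5R)-5-(hydroxymethyl)-2,2-dimethyl-1,3-dioxolan-4-yl]propan-2-ol | CC(C)(O)[C@@H]1OC(C)(C)O[C@@H]1CO | intermediate
3 | bis(methyl oxalate) of 2 (not isolated) | COC(=O)C(=O)OC(C)(C)[C@@H]1OC(C)(C)O[C@@H]1COC(=O)C(=O)OC | intermediate
4 | 2-[(4R,5R)-5-(hydroxymethyl)-2,2-dimethyl-1,3-dioxolan-4-yl]propan-2-yl methyl oxalate | COC(=O)C(=O)OC(C)(C)[C@@H]1OC(C)(C)O[C@@H]1CO | intermediate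
5 | methyl 2-[bis(2,2,2-trifluoroethoxy)phosphoryl]acetate | COC(=O)CP(=O)(OCC(F)(F)F)OCC(F)(F)F | starting material
6 | primary triflate of 4 (not isolated) | COC(=O)C(=O)OC(C)(C)[C@@H]1OC(C)(C)O[C@@H]1COS(=O)(=O)C(F)(F)F | intermediate
7 | methyl 2-[bis(2,2,2-trifluoroethoxy)phosphoryl]-3-[(4R,5R)-5-{2-[(methoxyoxalyl)oxy]propan-2-yl}-2,2-dimethyl-1,3-dioxolan-4-yl]propanoate (both C2 epimers) | COC(=O)C(=O)OC(C)(C)[C@@H]1OC(C)(C)O[C@@H]1CC(C(=O)OC)P(=O)(OCC(F)(F)F)OCC(F)(F)F | intermediate
8 | (R)-(−)-linalool, (3R)-3,7-dimethylocta-1,6-dien-3-ol | C=C[C@](C)(O)CCC=C(C)C | starting material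
9 | triethyl{[(3R)-3,7-dimethylocta-1,6-dien-3-yl]oxy}silane | C=C[C@](C)(O[Si](CC)(CC)CC)CCC=C(C)C | intermediate
10 | 3,3-dimethyl-5-[(3R)-3-methyl-3-(triethylsilyloxy)pent-4-en-1-yl]-1,2,4-trioxolane (ozonide, not isolated) | C=C[C@](C)(O[Si](CC)(CC)CC)CCC1OOC(C)(C)O1 | intermediate
11 | (4R)-4-methyl-4-(triethylsilyloxy)hex-5-enal | C=C[C@](C)(O[Si](CC)(CC)CC)CCC=O | intermediate
12 | 2,3-dibromopropene | C=C(Br)CBr | starting material
13 | sodium benzenesulfinate | [Na+].[O-]S(=O)c1ccccc1 | starting material
14 | [(2-bromoprop-2-en-1-yl)sulfonyl]benzene | C=C(Br)CS(=O)(=O)c1ccccc1 | intermediate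
15 | (6R)-6-methyl-2-methylidene-1-(phenylsulfonyl)-6-(triethylsilyloxy)oct-7-en-3-ol (both C3 epimers) | C=C[C@](C)(O[Si](CC)(CC)CC)CCC(O)C(=C)CS(=O)(=O)c1ccccc1 | intermediate
16 | ethyl (4Z,8R)-8-methyl-4-[(phenylsulfonyl)methyl]-8-(triethylsilyloxy)deca-4,9-dienoate | CCOC(=O)CC/C(CS(=O)(=O)c1ccccc1)=C/CC[C@@](C)(O[Si](CC)(CC)CC)C=C | intermediate
17 | (4Z,8R)-8-methyl-4-[(phenylsulfonyl)methyl]-8-(triethylsilyloxy)deca-4,9-dienal | O=CCC/C(CS(=O)(=O)c1ccccc1)=C/CC[C@@](C)(O[Si](CC)(CC)CC)C=C | intermediate
18 | methyl (2Z,6Z,10R)-2-({(4R,5R)-5-{2-[(methoxyoxalyl)oxy]propan-2-yl}-2,2-dimethyl-1,3-dioxolan-4-yl}methyl)-10-methyl-6-[(phenylsulfonyl)methyl]-10-(triethylsilyloxy)dodeca-2,6,11-trienoate | COC(=O)C(=O)OC(C)(C)[C@@H]1OC(C)(C)O[C@@H]1C/C(C(=O)OC)=C/CC/C(CS(=O)(=O)c1ccccc1)=C/CC[C@@](C)(O[Si](CC)(CC)CC)C=C | intermediate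
19 | cesium salt of the oxalate half-ester of 18 | [Cs+].[O-]C(=O)C(=O)OC(C)(C)[C@@H]1OC(C)(C)O[C@@H]1C/C(C(=O)OC)=C/CC/C(CS(=O)(=O)c1ccccc1)=C/CC[C@@](C)(O[Si](CC)(CC)CC)C=C | intermediate
20 | methyl (13R)-2α,3α-(isopropylidenedioxy)-13-(triethylsilyloxy)labda-8(17),14-dien-20-oate | C=C[C@](C)(O[Si](CC)(CC)CC)CC[C@H]1C(=C)CC[C@H]2C(C)(C)[C@@H]3OC(C)(C)O[C@@H]3C[C@]12C(=O)OC | intermediate
21 | (13R)-2α,3α-(isopropylidenedioxy)-13-(triethylsilyloxy)labda-8(17),14-dien-20-ol | C=C[C@](C)(O[Si](CC)(CC)CC)CC[C@H]1C(=C)CC[C@H]2C(C)(C)[C@@H]3OC(C)(C)O[C@@H]3C[C@]12CO | intermediate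
22 | (13R)-20-acetoxy-2α,3α-(isopropylidenedioxy)-13-(triethylsilyloxy)labda-8(17),14-diene | C=C[C@](C)(O[Si](CC)(CC)CC)CC[C@H]1C(=C)CC[C@H]2C(C)(C)[C@@H]3OC(C)(C)O[C@@H]3C[C@]12COC(C)=O | intermediate
23 | (13R)-20-acetoxylabda-8(17),14-diene-2α,3α,13-triol | C=C[C@](C)(O)CC[C@H]1C(=C)CC[C@H]2C(C)(C)[C@H](O)[C@H](O)C[C@]12COC(C)=O | intermediate
24 | angelic acid, (2Z)-2-methylbut-2-enoic acid | C/C=C(/C)C(=O)O | starting material
25 | angelic 2,4,6-trichlorobenzoic anhydride (not isolated) | C/C=C(/C)C(=O)OC(=O)c1c(Cl)cc(Cl)cc1Cl | intermediate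
26 | (13R)-20-acetoxy-2α-angeloyloxylabda-8(17),14-diene-3α,13-diol | C=C[C@](C)(O)CC[C@H]1C(=C)CC[C@H]2C(C)(C)[C@H](O)[C@H](OC(=O)/C(C)=C\C)C[C@]12COC(C)=O | intermediate
27 | (13R)-20-acetoxy-2α-angeloyloxylabda-8(17),14-diene-3α,7α,13-triol (CNP0251485.1) | C=C[C@](C)(O)CC[C@H]1C(=C)[C@H](O)C[C@H]2C(C)(C)[C@H](O)[C@H](OC(=O)/C(C)=C\C)C[C@]12COC(C)=O | target

## Step count and least certain steps

Total step count: 17. Longest linear sequence: 13 steps, from 8 through steps 4, 5, 7, 8, 9, 10, 11, 12, 13, 14, 15, 16 and 17.

**Step 12 (key step, proposed new method).** The most likely failure is premature termination: the C10 α-ester radical is reduced by the reduced photocatalyst and protonated before it reaches C9, so the cascade stops after ring A. A second concern is erosion of facial selectivity in the first closure if the chair with O2 axial competes.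

Fallback with known chemistry, from 19 back to 20, closing the rings in two separate radical steps:
- 19 is irradiated with the same photocatalyst under the ordinary conjugate-addition conditions (0.1 M, water present), where reduction and protonation of the C10 radical are the normal outcome. This gives the monocyclic ester methyl (13R)-2α,3α-(isopropylidenedioxy)-17-(phenylsulfonyl)-13-(triethylsilyloxy)-9,10-secolabda-8,14-dien-20-oate F1.
- F1 is deprotonated twice with LiN(i-Pr)2 (2.2 equiv, THF, −78 °C), first at the sulfone α-carbon and then at C10. One equivalent of PhSeBr is taken up by the more basic ester enolate to give the 10-(phenylselanyl) ester F2.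
- (Bu3Sn)2 under irradiation in benzene at 80 °C regenerates the C10 radical without a hydrogen donor. 6-endo addition to C9 and loss of the sulfonyl radical then give 20.

**Step 3.** The most likely failure is slow SN2 displacement at the β-oxygenated, cis-flanked C1. That would leave time for acylation of the phosphonate carbanion by the oxalate methyl ester or for decomposition of the triflate.

Fallback, from 4 back to 7, replacing the polar alkylation by a radical conjugate addition:
- 4 is converted with I2, PPh3 and imidazole into the primary iodide 2-[(4R,5S)-5-(iodomethyl)-2,2-dimethyl-1,3-dioxolan-4-yl]propan-2-yl methyl oxalate F3.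
- The C1 radical made from F3 with (Me3Si)3SiH and AIBN (toluene, 80 °C) adds to methyl 2-[bis(2,2,2-trifluoroethoxy)phosphoryl]acrylate F4, prepared from 5 and paraformaldehyde (piperidine cat., then TsOH). This gives 7.

**Step 7.** The most likely failure is β-elimination of sulfinate from the alkenyl–nickel or alkenyl–chromium intermediate (allene formation) in competition with carbonyl addition.

Fallback, from 11 back to 15, building the same allylic alcohol without an alkenyl–metal species:
- Morita–Baylis–Hillman reaction of 11 with methyl acrylate (DABCO) gives methyl (6R)-3-hydroxy-6-methyl-2-methylidene-6-(triethylsilyloxy)oct-7-enoate F5.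
- i-Bu2AlH reduces F5 to (6R)-6-methyl-2-methylidene-6-(triethylsilyloxy)oct-7-ene-1,3-diol F6.
- MsCl and Et3N at −30 °C sulfonylate the primary allylic hydroxyl selectively to the mesylate F7, which is used crude with PhSO2Na in DMF to give 15.

**Step 17.** The most likely failure is loss of material at the last step through over-oxidation of the new allylic alcohol to the enone and competing attack on the angelate γ-methyl groups.

Fallback, from 22 back to 27, moving the hydroxylation before the angelate exists and changing the acylation method: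
- 22 is oxidised with SeO2 and t-BuOOH to (13R)-20-acetoxy-2α,3α-(isopropylidenedioxy)-13-(triethylsilyloxy)labda-8(17),14-dien-7α-ol F8.
- PPTS in MeOH gives (13R)-20-acetoxylabda-8(17),14-diene-2α,3α,7α,13-tetraol F9.
- Bu2SnO (MeOH, reflux) forms the 2,3-O-dibutylstannylene acetal F10 on the cis-diol only. The equatorial O2 of F10 is then acylated with mixed anhydride 25 at rt, leaving the axial 7α-hydroxyl free, to give 27.

## Further compounds

F1 | step 12 | methyl (13R)-2α,3α-(isopropylidenedioxy)-17-(phenylsulfonyl)-13-(triethylsilyloxy)-9,10-secolabda-8,14-dien-20-oate (both C10 epimers) | COC(=O)C1C[C@H]2OC(C)(C)O[C@H]2C(C)(C)[C@@H]1CC/C(CS(=O)(=O)c1ccccc1)=C/CC[C@@](C)(O[Si](CC)(CC)CC)C=C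
F2 | step 12 | methyl (13R)-2α,3α-(isopropylidenedioxy)-10-(phenylselanyl)-17-(phenylsulfonyl)-13-(triethylsilyloxy)-9,10-secolabda-8,14-dien-20-oate | COC(=O)C1([Se]c3ccccc3)C[C@H]2OC(C)(C)O[C@H]2C(C)(C)[C@@H]1CC/C(CS(=O)(=O)c1ccccc1)=C/CC[C@@](C)(O[Si](CC)(CC)CC)C=C
F3 | step 3 | 2-[(4R,5S)-5-(iodomethyl)-2,2-dimethyl-1,3-dioxolan-4-yl]propan-2-yl methyl oxalate | COC(=O)C(=O)OC(C)(C)[C@@H]1OC(C)(C)O[C@@H]1CI
F4 | step 3 | methyl 2-[bis(2,2,2-trifluoroethoxy)phosphoryl]acrylate | C=C(C(=O)OC)P(=O)(OCC(F)(F)F)OCC(F)(F)F
F5 | step 7 | methyl (6R)-3-hydroxy-6-methyl-2-methylidene-6-(triethylsilyloxy)oct-7-enoate (both C3 epimers) | C=C[C@](C)(O[Si](CC)(CC)CC)CCC(O)C(=C)C(=O)OC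
F6 | step 7 | (6R)-6-methyl-2-methylidene-6-(triethylsilyloxy)oct-7-ene-1,3-diol (both C3 epimers) | C=C[C@](C)(O[Si](CC)(CC)CC)CCC(O)C(=C)CO
F7 | step 7 | (6R)-3-hydroxy-6-methyl-2-methylidene-6-(triethylsilyloxy)oct-7-en-1-yl methanesulfonate | C=C[C@](C)(O[Si](CC)(CC)CC)CCC(O)C(=C)COS(C)(=O)=O
F8 | step 17 | (13R)-20-acetoxy-2α,3α-(isopropylidenedioxy)-13-(triethylsilyloxy)labda-8(17),14-dien-7α-ol | C=C[C@](C)(O[Si](CC)(CC)CC)CC[C@H]1C(=C)[C@H](O)C[C@H]2C(C)(C)[C@@H]3OC(C)(C)O[C@@H]3C[C@]12COC(C)=O
F9 | step 17 | (13R)-20-acetoxylabda-8(17),14-diene-2α,3α,7α,13-tetraol | C=C[C@](C)(O)CC[C@H]1C(=C)[C@H](O)C[C@H]2C(C)(C)[C@H](O)[C@H](O)C[C@]12COC(C)=O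
F10 | step 17 | 2,3-O-dibutylstannylene acetal of F9 | C=C[C@](C)(O)CC[C@H]1C(=C)[C@H](O)C[C@H]2C(C)(C)[C@@H]3O[Sn](CCCC)(CCCC)O[C@@H]3C[C@]12COC(C)=O
A1 | alternative 1 | (3R,6E,10Z,14S)-11-(acetoxymethyl)-14,15-epoxy-3,7,15-trimethylhexadeca-1,6,10-trien-3-ol | C=C[C@](C)(O)CC/C=C(\C)CC/C=C(\COC(C)=O)CC[C@@H]1OC1(C)C
A2 | alternative 1 | (13R)-20-acetoxylabda-8(17),14-diene-3β,13-diol | C=C[C@](C)(O)CC[C@H]1C(=C)CC[C@H]2C(C)(C)[C@@H](O)CC[C@]12COC(C)=O
A3 | alternative 2 | bicyclic 8-ketone of rings A and B with 2α,3α-acetonide and C20 acetate, no C9 chain | O=C1CC[C@H]2C(C)(C)[C@@H]3OC(C)(C)O[C@@H]3C[C@]2(COC(C)=O)C1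
A4 | alternative 2 | 9β-(3-oxobutyl) derivative of A3 (8,13-diketone) | CC(=O)CC[C@H]1C(=O)CC[C@H]2C(C)(C)[C@@H]3OC(C)(C)O[C@@H]3C[C@]12COC(C)=O
A5 | alternative 2 | 8(17)-methylene C13 methyl ketone from A4 | CC(=O)CC[C@H]1C(=C)CC[C@H]2C(C)(C)[C@@H]3OC(C)(C)O[C@@H]3C[C@]12COC(C)=O
A6 | alternative 3 | (3R,6E,10Z)-11-(hydroxymethyl)-3,7,15-trimethylhexadeca-1,6,10,14-tetraen-3-ol (20-hydroxygeranyllinalool) | C=C[C@](C)(O)CC/C=C(\C)CC/C=C(\CO)CCC=C(C)C
A7 | alternative 3 | (13R)-labda-8(17),14-diene-13,20-diol | C=C[C@](C)(O)CC[C@H]1C(=C)CC[C@H]2C(C)(C)CCC[C@]12CO
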